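# Proposed total synthesis of Ascomindone B

## Structural features

Ascomindone B consists of four benzene rings and one cyclopentenone: an inden-1-one (ring C is its benzo ring, with OH on C4 and OMe on C6) carries ring B on C2 and ring D, a 2,6-dihydroxy-4-methylphenyl group, on C3, and ring B is joined through an ether oxygen to ring A, a methyl 2-hydroxy-4-methylbenzoate. In ring B the ether oxygen stands on C1 between the hydroxyl on C2 and C6 (the carbon bonded to indenone C2), and the methoxy group on C4 is para to the ether oxygen; in ring A the ester on C1 is flanked by the C2 hydroxyl and the C6 ether oxygen. In ring C the carbonyl-bearing carbon C7a is meta to both oxygens, whereas C3a is ortho to the C4 hydroxyl and para to the C6 methoxy group. There is no stereocentre, and since the SMILES defines no axis, the aryl–indenone bonds are assumed to rotate freely and the compound is treated as achiral. Fragile points are the five free phenols on electron-rich rings, the enone, and the ring A/ring B array, in which a phenoxide on ring B C2 can attack ring A (aryl migration of the Smiles type, or lactonisation onto the ester). The real difficulty is the fully substituted C2=C3 bond, which lies between two ortho-substituted aryl groups and the peri oxygen on C4: the right aryl group must end up on each carbon, and OH (not OMe) must end up on C4, although the two ring C oxygens activate the same positions and differ only as OH and OMe. A second difficulty is the diaryl ether, whose ring B carbon has two ortho substituents. The key step exploits the fact that C1 and C3 sit on the adjacent ring C carbons C7a and C3a: read as an aldol condensation, C2=C3 reveals a C3 ketone and a C1 enolate, and tying that enolate oxygen to C3 gives an enol lactone that an aryl nucleophile (ring D) can open at C3.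

## Logic of the disconnections

25 ⇒ 24. No skeletal bond is cut; the five phenolic O–H bonds become O–CH2OMe. Free phenols would quench the organolithium of the key step and are prone to oxidation. The forward step must remove five acetals with acid while leaving the two aryl methyl ethers, the methyl ester and the enone intact.

24 ⇒ 18 + 21 (key disconnection). The bonds cut are C3–C1′ (to ring D) and C2=C3. Reading C2=C3 as an aldol condensation gives the C3 ketone and the C1 enolate 22; cutting C3–C1′ as an acyl substitution and joining the enolate oxygen to C3 gives the enol lactone 18. In one sentence: 21 opens the enol lactone 18 and the enolate so released closes the indenone by aldol condensation. The five-membered ring, the tetrasubstituted alkene and the most hindered aryl–carbon bond all disappear, and the regiochemistry is stored in the connectivity of 18: its carbonyl carbon (next to the C4 oxygen) becomes C3 and its enol carbon becomes C1. The forward step demands that 21 adds once, to the lactone and not to the ring A ester, and that the aldol closes onto a ketone flanked by four ortho substituents.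

18 ⇒ 17. The enol C–O bond (O to C1) is cut, giving an open alkynyl acid. The forward step is a carboxylate addition to the alkyne and must be 5-exo, not 6-endo.

17 ⇒ 16 ⇒ 15 (from 11) + 14. After adjusting the oxidation level (acid from aldehyde), the C7a–C(sp) bond is cut, giving two fragments of similar size. The forward coupling relies on the ortho formyl group of 14 to activate its C–Br bond.

14 ⇒ 13 ⇒ 12. No skeletal bond is cut. The C4 oxygen of ring C is told apart from the C6 oxygen by cleaving only the methyl ether ortho to the formyl group; bromine already marks C7a and the formyl carbon is the future C3. This reaches a commercial, regiodefined arene.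

11 ⇒ 10 ⇒ 9. The C6(ring B)–C(sp) bond is cut back to the aryl bromide, and the two acetals back to phenols.

9 ⇒ 7 ⇒ 6 ⇒ 5. The ring B C2–O bond is traced to a C2–CHO group (oxidative aryl migration), so the two neighbouring ring B oxygens are never free together before the ether is in place. The ring A hydroxyl is traced through a methyl ether to a C–F bond. The forward steps need site-selective substitution of fluoride and cleavage of only the ester-chelated methyl ether.

5 ⇒ 3 + 4. The diaryl ether bond O–C6(ring A) is cut, giving a commercial phenol and a symmetric difluoro ester. The forward substitution must work with a hindered, weakly nucleophilic phenoxide.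

3 ⇒ 1 and 20 ⇒ 19. The C1–CO2Me bond of ring A comes from metalation between two fluorines; 21 comes from metalation of 20 between its two acetal oxygens, and 20 from 19 by O-alkylation.

## Other disconnections considered

Alternative 1: Larock indenone annulation, the first route that comes to mind. The cut is C1–C2 and C3–C3a; the forward key step is a palladium-catalysed annulation of 2-bromo-5-methoxy-3-(methoxymethoxy)benzaldehyde A1 with the diarylalkyne A2 to give 24 directly. The chosen plan is preferred because the orientation of alkyne insertion would rest on small differences between two ortho-substituted aryl termini; the bulkier 2,6-disubstituted ring D would be expected to end next to the carbonyl, on C2, which is the wrong carbon. In addition, the arylpalladium species flanked by formyl and acetal groups must add to a doubly hindered alkyne, and A1 itself requires halogenation between the formyl group and an oxygen of an arene with three activated positions. In 18 both regiochemical questions are settled by connectivity.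

Alternative 2: Nazarov cyclisation. The cut is C3–C3a only; the forward key step is an acid-promoted 4π-electrocyclisation of the 1,2,3-triarylpropenone A3 to the trans-2,3-diarylindanone A4, followed by dehydrogenation to 24. The chosen plan is preferred because ring closure could occur ortho to either oxygen of ring C, both positions being activated, so the OH/OMe pattern is not secured. The acid needed is also at odds with the acetals, the β-aryl group with two ortho oxygens is twisted out of conjugation, and an extra oxidation is needed.

Alternative 3: formal intramolecular alkyne–carbonyl metathesis. The cut is C2=C3 with transfer of the ketone oxygen to C1; the precursor is the ortho-alkynyl diaryl ketone A5, and the forward key step is a carbonyl-assisted hydration of the alkyne followed by aldol condensation to 24. The chosen plan is preferred because activation of the alkyne by acid or a carbophilic metal lets the ketone oxygen attack either alkyne carbon. Attack in the 6-endo mode, at the carbon whose positive charge ring B stabilises, gives the aromatic 2-benzopyrylium ion A6, which cannot lead to the indenone. The chosen plan performs the same oxygen transposition earlier, with a carboxylate under base where 5-exo closure is the rule, and purifies 18 before ring D is introduced.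

Key step: step 14

## Route

Step 1
Reactants: 1 3,5-difluorotoluene
Product: 3 methyl 2,6-difluoro-4-methylbenzoate, via aryllithium 2 (not isolated)
Conditions: n-BuLi, THF, -78 °C; then added to ClCO2Me, THF, -78 → 0 °C
Reagents that add atoms: methyl chloroformate, COC(=O)Cl
Why: The C–H between the two fluorines of 1 is the most acidic ring position, so ortho-lithiation should give 2 regioselectively; acylation with the chloroformate (inverse addition, low temperature) should give 3 without aryne formation or double addition.

Step 2
Reactants: 3 methyl 2,6-difluoro-4-methylbenzoate; 4 3-bromo-2-hydroxy-5-methoxybenzaldehyde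
Product: 5 methyl 2-(2-bromo-6-formyl-4-methoxyphenoxy)-6-fluoro-4-methylbenzoate
Conditions: Cs2CO3, DMSO, 100 °C (3 in excess)
Reagents that add atoms: none
Why: Nucleophilic aromatic substitution (SNAr): the phenoxide of 4 attacks a fluorine-bearing carbon of 3, the Meisenheimer intermediate being stabilised by the ortho ester and the remaining fluorine; the excess of 3 and the weak nucleophile should hold the reaction at mono-substitution.

Step 3
Reactants: 5 fluoro diaryl ether aldehyde
Product: 6 methyl 2-(2-bromo-6-formyl-4-methoxyphenoxy)-6-methoxy-4-methylbenzoate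
Conditions: NaOMe, MeOH/THF, 50 °C
Reagents that add atoms: sodium methoxide, [Na+].[O-]C
Why: Second SNAr: methoxide should displace the remaining fluoride, which is ortho to the ester and a far better site than the two aryloxy-bearing carbons; transesterification is degenerate with a methyl ester.

Step 4
Reactants: 6 methoxy diaryl ether aldehyde
Product: 7 methyl 2-(2-bromo-6-formyl-4-methoxyphenoxy)-6-hydroxy-4-methylbenzoate
Conditions: BCl3, CH2Cl2, -78 → 0 °C; aqueous work-up
Reagents that add atoms: none
Why: Chelation-controlled ether cleavage: BCl3 binds the ester carbonyl and the ortho methoxy oxygen of ring A in a six-membered chelate and chloride removes that methyl group only; the ring B methoxy group has no neighbouring carbonyl and should survive.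

Step 5
Reactants: 7 salicylate diaryl ether aldehyde
Product: 9 methyl 2-(2-bromo-6-hydroxy-4-methoxyphenoxy)-6-hydroxy-4-methylbenzoate, via aryl formate 8 (not isolated)
Conditions: mCPBA, CH2Cl2, 23 → 40 °C; then K2CO3 (cat.), MeOH, 0 °C
Reagents that add atoms: 3-chloroperoxybenzoic acid, OOC(=O)c1cccc(Cl)c1
Why: Baeyer–Villiger oxidation of an aryl aldehyde: the ortho aryloxy oxygen favours aryl over hydride migration in the Criegee intermediate, giving formate 8, which cold methanolysis should cleave to the phenol; unmasking this oxygen only now keeps the two ring B oxygens from being free together before the ether exists.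

Step 6
Reactants: 9 diphenol diaryl ether bromide
Product: 10 methyl 2-[2-bromo-4-methoxy-6-(methoxymethoxy)phenoxy]-6-(methoxymethoxy)-4-methylbenzoate
Conditions: NaH, MOMCl, DMF, 0 → 23 °C
Reagents that add atoms: chloromethyl methyl ether, COCCl
Why: Williamson-type O-alkylation of both phenoxides gives the bis-acetal; the acetals tolerate base, palladium catalysis and organolithium reagents and are removed together at the end.

Step 7
Reactants: 10 bis-acetal aryl bromide
Product: 11 methyl 2-[4-methoxy-2-(methoxymethoxy)-6-[2-(trimethylsilyl)ethynyl]phenoxy]-6-(methoxymethoxy)-4-methylbenzoate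
Conditions: HC≡CSiMe3, PdCl2(PPh3)2 (cat.), CuI (cat.), Et3N, DMF, 80 °C (sealed vessel)
Reagents that add atoms: ethynyltrimethylsilane, C#C[Si](C)(C)C
Why: Sonogashira coupling of the aryl bromide with the silyl-capped alkyne; the silyl group prevents double coupling and alkyne homocoupling.

Step 8
Reactants: 12 2-bromo-4,6-dimethoxybenzaldehyde
Product: 13 2-bromo-6-hydroxy-4-methoxybenzaldehyde
Conditions: BCl3, CH2Cl2, -78 → 0 °C; aqueous work-up
Reagents that add atoms: none
Why: Chelation-controlled demethylation: BCl3 bridges the formyl oxygen and the ortho methoxy oxygen, so only the 6-methoxy group should be cleaved; this step decides which ring C oxygen becomes the C4 hydroxyl of the target.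

Step 9
Reactants: 13 2-bromo-6-hydroxy-4-methoxybenzaldehyde
Product: 14 2-bromo-4-methoxy-6-(methoxymethoxy)benzaldehyde
Conditions: MOMCl, i-Pr2NEt, CH2Cl2, 0 → 40 °C
Reagents that add atoms: chloromethyl methyl ether, COCCl
Why: O-alkylation of the phenol as its methoxymethyl acetal; a free peri phenoxide would deactivate the lactone carbonyl in the key step.

Step 10
Reactants: 11 silyl alkyne; 14 2-bromo-4-methoxy-6-(methoxymethoxy)benzaldehyde
Product: 16 methyl 2-[2-[2-[2-formyl-5-methoxy-3-(methoxymethoxy)phenyl]ethynyl]-4-methoxy-6-(methoxymethoxy)phenoxy]-6-(methoxymethoxy)-4-methylbenzoate, via terminal alkyne 15 (not isolated)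
Conditions: K2CO3 (cat.), MeOH/THF, 23 °C; then 14, PdCl2(PPh3)2 (cat.), CuI (cat.), Et3N, 60 °C
Reagents that add atoms: none
Why: Methanolysis of the C–Si bond frees the terminal alkyne 15, which is coupled without isolation with bromide 14 (Sonogashira coupling); the ortho formyl group activates 14 for oxidative addition.

Step 11
Reactants: 16 diarylalkyne aldehyde
Product: 17 4-methoxy-2-[2-[5-methoxy-2-[2-(methoxycarbonyl)-3-(methoxymethoxy)-5-methylphenoxy]-3-(methoxymethoxy)phenyl]ethynyl]-6-(methoxymethoxy)benzoic acid
Conditions: NaClO2, NaH2PO4, 2-methyl-2-butene, t-BuOH/H2O, 23 °C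
Reagents that add atoms: sodium chlorite, [Na+].[O-]Cl=O
Why: Pinnick oxidation should convert the hindered aldehyde into the acid under buffered conditions that leave the alkyne, the acetals and the methyl ester untouched; the alkene scavenges hypochlorous acid.

Step 12
Reactants: 17 alkynyl benzoic acid
Product: 18 methyl 2-[2-[(Z)-[6-methoxy-4-(methoxymethoxy)-3-oxo-2-benzofuran-1(3H)-ylidene]methyl]-4-methoxy-6-(methoxymethoxy)phenoxy]-6-(methoxymethoxy)-4-methylbenzoate
Conditions: DBU (0.5 equiv), MeCN, 60 °C
Reagents that add atoms: none
Why: Base-catalysed cycloisomerisation: the carboxylate adds anti across the alkyne in a 5-exo-dig closure, which should give the (Z)-enol lactone (a 3-ylidenephthalide); without a carbophilic metal or acid the 6-endo mode to the isocoumarin should be minor.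

Step 13
Reactants: 19 orcinol (5-methylbenzene-1,3-diol)
Product: 20 1,3-bis(methoxymethoxy)-5-methylbenzene
Conditions: MOMCl, i-Pr2NEt, CH2Cl2, 0 → 23 °C
Reagents that add atoms: chloromethyl methyl ether, COCCl
Why: Double O-alkylation of the diol; the two acetal oxygens later direct lithiation to the carbon between them.

Step 14
Reactants: 18 (Z)-enol lactone; 20 1,3-bis(methoxymethoxy)-5-methylbenzene
Product: 24 methyl 2-[2-[3-[2,6-bis(methoxymethoxy)-4-methylphenyl]-6-methoxy-4-(methoxymethoxy)-1-oxo-1H-inden-2-yl]-4-methoxy-6-(methoxymethoxy)phenoxy]-6-(methoxymethoxy)-4-methylbenzoate, via aryllithium 21 (not isolated), via keto enolate 22 (not isolated), via aldol adduct 23 (not isolated)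
Conditions: 20, n-BuLi, THF, 0 °C; then 18, THF, -78 → 0 °C; then aq. HCl (1 M), THF, 0 → 23 °C
Reagents that add atoms: none
Why: Directed ortho-lithiation of 20 between its two acetal oxygens gives 21, which should add to the lactone carbonyl of 18, a planar and strained enol lactone that is more electrophilic and more accessible than the ring A ester, which is twisted out of conjugation by two ortho substituents. The tetrahedral alkoxide collapses by expelling the enolate oxygen to give 22, whose new C3 ketone carries four ortho substituents and should therefore resist a second addition. The enolate carbon C2 then attacks the C3 ketone held on the neighbouring ring carbon, a 5-(enolexo)-exo-trig aldol closure that forms the five-membered carbocycle (adduct 23). On acid work-up the tertiary, doubly benzylic C3 hydroxyl ionises easily (the cation is stabilised by ring D) and loss of the C2 proton gives the conjugated indenone, which drains any retro-aldol equilibrium. The closest known reaction type is the classical conversion of 3-benzylidenephthalides into 2,3-diarylinden-1-ones with aryl Grignard reagents. The two stereocentres of 23 are transient and are destroyed in the dehydration, so no stereocontrol is needed. Regiochemistry is a matter of connectivity and not of selectivity, since the lactone carbonyl carbon next to the C4 oxygen becomes C3 with ring D and the enol carbon becomes C1; the one selectivity needed, lactone over ester, is secured by the geometry of 18.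

Step 15
Reactants: 24 penta-acetal indenone
Product: 25 Ascomindone B, methyl 2-[2-[3-(2,6-dihydroxy-4-methylphenyl)-4-hydroxy-6-methoxy-1-oxo-1H-inden-2-yl]-6-hydroxy-4-methoxyphenoxy]-6-hydroxy-4-methylbenzoate
Conditions: HCl (3 M in MeOH), THF, 40 °C
Reagents that add atoms: none
Why: Acid-catalysed acetal exchange with methanol should remove all five methoxymethyl groups as dimethoxymethane; the aryl methyl ethers, the methyl ester (exchange in methanol is degenerate) and the indenone should survive.

## Compound list

1 | 3,5-difluorotoluene (1,3-difluoro-5-methylbenzene) | Cc1cc(F)cc(F)c1 | starting material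
2 | 2,6-difluoro-4-methylphenyllithium | [Li]c1c(F)cc(C)cc1F | intermediate
3 | methyl 2,6-difluoro-4-methylbenzoate | COC(=O)c1c(F)cc(C)cc1F | intermediate
4 | 3-bromo-2-hydroxy-5-methoxybenzaldehyde | O=Cc1cc(OC)cc(Br)c1O | starting material
5 | methyl 2-(2-bromo-6-formyl-4-methoxyphenoxy)-6-fluoro-4-methylbenzoate | COC(=O)c1c(F)cc(C)cc1Oc1c(Br)cc(OC)cc1C=O | intermediate
6 | methyl 2-(2-bromo-6-formyl-4-methoxyphenoxy)-6-methoxy-4-methylbenzoate | COC(=O)c1c(OC)cc(C)cc1Oc1c(Br)cc(OC)cc1C=O | intermediate
7 | methyl 2-(2-bromo-6-formyl-4-methoxyphenoxy)-6-hydroxy-4-methylbenzoate | COC(=O)c1c(O)cc(C)cc1Oc1c(Br)cc(OC)cc1C=O | intermediate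
8 | methyl 2-[2-bromo-6-(formyloxy)-4-methoxyphenoxy]-6-hydroxy-4-methylbenzoate | COC(=O)c1c(O)cc(C)cc1Oc1c(Br)cc(OC)cc1OC=O | intermediate
9 | methyl 2-(2-bromo-6-hydroxy-4-methoxyphenoxy)-6-hydroxy-4-methylbenzoate | COC(=O)c1c(O)cc(C)cc1Oc1c(Br)cc(OC)cc1O | intermediate
10 | methyl 2-[2-bromo-4-methoxy-6-(methoxymethoxy)phenoxy]-6-(methoxymethoxy)-4-methylbenzoate | COC(=O)c1c(OCOC)cc(C)cc1Oc1c(Br)cc(OC)cc1OCOC | intermediate
11 | methyl 2-[4-methoxy-2-(methoxymethoxy)-6-[2-(trimethylsilyl)ethynyl]phenoxy]-6-(methoxymethoxy)-4-methylbenzoate | COC(=O)c1c(OCOC)cc(C)cc1Oc1c(C#C[Si](C)(C)C)cc(OC)cc1OCOC | intermediate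
12 | 2-bromo-4,6-dimethoxybenzaldehyde | O=Cc1c(Br)cc(OC)cc1OC | starting material
13 | 2-bromo-6-hydroxy-4-methoxybenzaldehyde | O=Cc1c(Br)cc(OC)cc1O | intermediate
14 | 2-bromo-4-methoxy-6-(methoxymethoxy)benzaldehyde | O=Cc1c(Br)cc(OC)cc1OCOC | intermediate
15 | methyl 2-[2-ethynyl-4-methoxy-6-(methoxymethoxy)phenoxy]-6-(methoxymethoxy)-4-methylbenzoate | COC(=O)c1c(OCOC)cc(C)cc1Oc1c(C#C)cc(OC)cc1OCOC | intermediate
16 | methyl 2-[2-[2-[2-formyl-5-methoxy-3-(methoxymethoxy)phenyl]ethynyl]-4-methoxy-6-(methoxymethoxy)phenoxy]-6-(methoxymethoxy)-4-methylbenzoate | COC(=O)c1c(OCOC)cc(C)cc1Oc1c(C#Cc2cc(OC)cc(OCOC)c2C=O)cc(OC)cc1OCOC | intermediate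
17 | 4-methoxy-2-[2-[5-methoxy-2-[2-(methoxycarbonyl)-3-(methoxymethoxy)-5-methylphenoxy]-3-(methoxymethoxy)phenyl]ethynyl]-6-(methoxymethoxy)benzoic acid | COC(=O)c1c(OCOC)cc(C)cc1Oc1c(C#Cc2cc(OC)cc(OCOC)c2C(=O)O)cc(OC)cc1OCOC | intermediate
18 | methyl 2-[2-[(Z)-[6-methoxy-4-(methoxymethoxy)-3-oxo-2-benzofuran-1(3H)-ylidene]methyl]-4-methoxy-6-(methoxymethoxy)phenoxy]-6-(methoxymethoxy)-4-methylbenzoate | O=C1O/C(=C\c2cc(OC)cc(OCOC)c2Oc2cc(C)cc(OCOC)c2C(=O)OC)c2cc(OC)cc(OCOC)c12 | intermediate
19 | orcinol (5-methylbenzene-1,3-diol) | Cc1cc(O)cc(O)c1 | starting material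
20 | 1,3-bis(methoxymethoxy)-5-methylbenzene | Cc1cc(OCOC)cc(OCOC)c1 | intermediate
21 | 2,6-bis(methoxymethoxy)-4-methylphenyllithium | Cc1cc(OCOC)c([Li])c(OCOC)c1 | intermediate
22 | lithium enolate, methyl 2-[2-[(Z)-2-[2-[2,6-bis(methoxymethoxy)-4-methylbenzoyl]-5-methoxy-3-(methoxymethoxy)phenyl]-2-(lithiooxy)ethenyl]-4-methoxy-6-(methoxymethoxy)phenoxy]-6-(methoxymethoxy)-4-methylbenzoate | [Li]O/C(=C\c1cc(OC)cc(OCOC)c1Oc1cc(C)cc(OCOC)c1C(=O)OC)c1cc(OC)cc(OCOC)c1C(=O)c1c(OCOC)cc(C)cc1OCOC | intermediate
23 | methyl 2-[2-[3-[2,6-bis(methoxymethoxy)-4-methylphenyl]-3-hydroxy-6-methoxy-4-(methoxymethoxy)-1-oxo-2,3-dihydro-1H-inden-2-yl]-4-methoxy-6-(methoxymethoxy)phenoxy]-6-(methoxymethoxy)-4-methylbenzoate (transient mixture of racemic diastereomers) | O=C1C(c2cc(OC)cc(OCOC)c2Oc2cc(C)cc(OCOC)c2C(=O)OC)C(O)(c2c(OCOC)cc(C)cc2OCOC)c2c(OCOC)cc(OC)cc21 | intermediate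
24 | methyl 2-[2-[3-[2,6-bis(methoxymethoxy)-4-methylphenyl]-6-methoxy-4-(methoxymethoxy)-1-oxo-1H-inden-2-yl]-4-methoxy-6-(methoxymethoxy)phenoxy]-6-(methoxymethoxy)-4-methylbenzoate | O=C1C(c2cc(OC)cc(OCOC)c2Oc2cc(C)cc(OCOC)c2C(=O)OC)=C(c2c(OCOC)cc(C)cc2OCOC)c2c(OCOC)cc(OC)cc21 | intermediate
25 | Ascomindone B, methyl 2-[2-[3-(2,6-dihydroxy-4-methylphenyl)-4-hydroxy-6-methoxy-1-oxo-1H-inden-2-yl]-6-hydroxy-4-methoxyphenoxy]-6-hydroxy-4-methylbenzoate | COC(=O)c1c(O)cc(C)cc1Oc1c(O)cc(OC)cc1C1=C(c2c(O)cc(C)cc2O)c2c(O)cc(OC)cc2C1=O | target

## Step count and least certain steps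

Total: 15 steps. Longest linear sequence: 12 steps (steps 1–7, 10–12, 14, 15).

Step 14 (key step). The aryllithium may add to the ring A ester in competition with the lactone, or fail to add because the lactone carbonyl is shielded by the neighbouring acetal; the aldol closure onto the congested ketone may also stall in favour of retro-aldol. The fallback sets out from 16 and 20 and returns at 24. Reagent 21, made from 20 as in step 14, is added to the aldehyde of 16, a far less hindered electrophile, to give the diaryl carbinol F1. A catalytic alkoxide base (KOt-Bu, THF) then closes the alkoxide onto the alkyne in the 5-exo-dig mode to give the (Z)-1-arylmethylidene-3-aryl-1,3-dihydroisobenzofuran F2. DDQ in wet CH2Cl2 removes hydride from the doubly benzylic C–H next to oxygen, and water adds to the cation; the resulting hemiketal is the protonated form of the first adduct of step 14, which opens and undergoes the same aldol condensation on treatment with acid to give 24.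

Step 2. The substitution may be too slow, because the phenoxide of 4 is weakly nucleophilic and hindered by two ortho groups, so that the aldehyde decomposes at the temperature needed. The fallback sets out from 4 and returns at 5, and replaces SNAr by ligand coupling at trivalent iodine. Commercial 1-fluoro-3-iodo-5-methylbenzene is lithiated between fluorine and iodine (LDA, THF, -78 °C) and trapped with methyl chloroformate to give methyl 2-fluoro-6-iodo-4-methylbenzoate F3. Oxidation with mCPBA and TsOH in the presence of 1,3,5-trimethoxybenzene gives the aryl(2,4,6-trimethoxyphenyl)iodonium tosylate F4. Phenol 4 is then O-arylated with F4 (K2CO3, MeCN, 40 °C), the electron-poor, ortho-substituted aryl group being transferred, to give 5.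

Step 3. Methoxide may attack an aryloxy-bearing carbon (ring A C6 or the formyl-activated ring B C1) and expel a phenoxide instead of fluoride, cleaving the diaryl ether. The fallback sets out from 3 and 4 and returns at 6, and reverses the order of the two substitutions so that no aryloxide leaving group is present when methoxide is used. One equivalent of NaOMe (MeOH, 0 °C) converts 3 into methyl 2-fluoro-6-methoxy-4-methylbenzoate F5, which is then coupled with the phenoxide of 4 (Cs2CO3, DMSO, 120 °C) to give 6.

Step 12. The carboxylate may close in the 6-endo mode to the isocoumarin, because the ring B aryl group stabilises positive charge on the distal alkyne carbon. The fallback sets out from 14 and 15 and returns at 18, and makes the C–C and C–O bonds in one copper-mediated event of the Castro–Stephens type, in which the five-membered enol lactone is the characteristic product. Aldehyde 14 is oxidised (NaClO2, NaH2PO4, 2-methyl-2-butene) to 2-bromo-4-methoxy-6-(methoxymethoxy)benzoic acid F6. Alkyne 15, isolated after the methanolysis stage of step 10, is then coupled with F6 (CuI, K2CO3, DMF, 100 °C) to give 18 directly.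

## Further compounds

F1 | step 14 | methyl 2-[2-[2-[2-[[2,6-bis(methoxymethoxy)-4-methylphenyl](hydroxy)methyl]-5-methoxy-3-(methoxymethoxy)phenyl]ethynyl]-4-methoxy-6-(methoxymethoxy)phenoxy]-6-(methoxymethoxy)-4-methylbenzoate (racemic) | COC(=O)c1c(OCOC)cc(C)cc1Oc1c(C#Cc2cc(OC)cc(OCOC)c2C(O)c2c(OCOC)cc(C)cc2OCOC)cc(OC)cc1OCOC
F2 | step 14 | methyl 2-[2-[(Z)-[3-[2,6-bis(methoxymethoxy)-4-methylphenyl]-6-methoxy-4-(methoxymethoxy)-2-benzofuran-1(3H)-ylidene]methyl]-4-methoxy-6-(methoxymethoxy)phenoxy]-6-(methoxymethoxy)-4-methylbenzoate (racemic) | COCOc1cc(C)cc(OCOC)c1C1O/C(=C\c2cc(OC)cc(OCOC)c2Oc2cc(C)cc(OCOC)c2C(=O)OC)c2cc(OC)cc(OCOC)c21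
F3 | step 2 | methyl 2-fluoro-6-iodo-4-methylbenzoate | COC(=O)c1c(F)cc(C)cc1I
F4 | step 2 | [3-fluoro-2-(methoxycarbonyl)-5-methylphenyl](2,4,6-trimethoxyphenyl)iodonium 4-methylbenzenesulfonate | COC(=O)c1c(F)cc(C)cc1[I+]c1c(OC)cc(OC)cc1OC.Cc1ccc(cc1)S([O-])(=O)=O
F5 | step 3 | methyl 2-fluoro-6-methoxy-4-methylbenzoate | COC(=O)c1c(F)cc(C)cc1OC
F6 | step 12 | 2-bromo-4-methoxy-6-(methoxymethoxy)benzoic acid | OC(=O)c1c(Br)cc(OC)cc1OCOC
A1 | alternative 1 | 2-bromo-5-methoxy-3-(methoxymethoxy)benzaldehyde | O=Cc1cc(OC)cc(OCOC)c1Br
A2 | alternative 1 | methyl 2-[2-[2-[2,6-bis(methoxymethoxy)-4-methylphenyl]ethynyl]-4-methoxy-6-(methoxymethoxy)phenoxy]-6-(methoxymethoxy)-4-methylbenzoate | COC(=O)c1c(OCOC)cc(C)cc1Oc1c(C#Cc2c(OCOC)cc(C)cc2OCOC)cc(OC)cc1OCOC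
A3 | alternative 2 | methyl 2-[2-[1-[2,6-bis(methoxymethoxy)-4-methylphenyl]-3-[3-methoxy-5-(methoxymethoxy)phenyl]-3-oxoprop-1-en-2-yl]-4-methoxy-6-(methoxymethoxy)phenoxy]-6-(methoxymethoxy)-4-methylbenzoate (alkene geometry not defined) | COC(=O)c1c(OCOC)cc(C)cc1Oc1c(C(=Cc2c(OCOC)cc(C)cc2OCOC)C(=O)c2cc(OC)cc(OCOC)c2)cc(OC)cc1OCOC
A4 | alternative 2 | methyl 2-[2-[trans-3-[2,6-bis(methoxymethoxy)-4-methylphenyl]-6-methoxy-4-(methoxymethoxy)-1-oxo-2,3-dihydro-1H-inden-2-yl]-4-methoxy-6-(methoxymethoxy)phenoxy]-6-(methoxymethoxy)-4-methylbenzoate (racemic, one enantiomer drawn) | O=C1[C@@H](c2cc(OC)cc(OCOC)c2Oc2cc(C)cc(OCOC)c2C(=O)OC)[C@H](c2c(OCOC)cc(C)cc2OCOC)c2c(OCOC)cc(OC)cc21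
A5 | alternative 3 | methyl 2-[2-[2-[2-[2,6-bis(methoxymethoxy)-4-methylbenzoyl]-5-methoxy-3-(methoxymethoxy)phenyl]ethynyl]-4-methoxy-6-(methoxymethoxy)phenoxy]-6-(methoxymethoxy)-4-methylbenzoate | COC(=O)c1c(OCOC)cc(C)cc1Oc1c(C#Cc2cc(OC)cc(OCOC)c2C(=O)c2c(OCOC)cc(C)cc2OCOC)cc(OC)cc1OCOC
A6 | alternative 3 | 1-[2,6-bis(methoxymethoxy)-4-methylphenyl]-6-methoxy-3-[5-methoxy-2-[2-(methoxycarbonyl)-3-(methoxymethoxy)-5-methylphenoxy]-3-(methoxymethoxy)phenyl]-8-(methoxymethoxy)-2-benzopyrylium cation | COC(=O)c1c(OCOC)cc(C)cc1Oc1c(-c2cc3cc(OC)cc(OCOC)c3c(-c3c(OCOC)cc(C)cc3OCOC)[o+]2)cc(OC)cc1OCOC
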